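Ring A of the target carries oxygen at C5, C8 and C8a. C5 and C8 are para, so ring A is a masked p-benzoquinone in which C8a is the β-carbon of the C5 enone. The route rests on disconnecting O1–C8a: an acylbenzoquinone bearing a (Z)-3-hydroxy-3-methylbutenyl chain at C4a undergoes an intramolecular oxa-Michael addition and enolisation. This closes pyran ring B and returns ring A as the 5,8-diol in one operation. The precursor comes from a p-dimethoxyarene (benzil, Z-alkenyl carbinol) by oxidative demethylation just before use; methylation of the free C8 hydroxyl then completes the target.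

Key step: step 8

Remark on the chemistry: ring positions follow chromene numbering (O1, C2 to C8a) throughout, also for intermediates in which ring B does not yet exist. The Wittig product is carried forward as an E/Z mixture, because both isomers are oxidised to the same diketone.

Step 1
Reactants: 1 2-hydroxy-5-methoxybenzaldehyde
Product: 2 3-bromo-2-hydroxy-5-methoxybenzaldehyde
Conditions: Br2 (1.05 equiv), NaOAc, AcOH, rt
Reagents that add atoms: bromine, BrBr
Why: Electrophilic aromatic bromination should go to the only free position ortho to the strongly activating hydroxyl, the para position being blocked by the methoxy group, while NaOAc buffers the HBr.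

Step 2
Reactants: 2 3-bromo-2-hydroxy-5-methoxybenzaldehyde
Product: 3 3-bromo-2,5-dimethoxybenzaldehyde
Conditions: CH3I, K2CO3, DMF, rt
Reagents that add atoms: iodomethane, CI
Why: Williamson O-methylation of the phenoxide is the only possible alkylation, since the molecule has no other acidic site.

Step 3
Reactants: 3 3-bromo-2,5-dimethoxybenzaldehyde; 4 (4-methoxybenzyl)triphenylphosphonium chloride
Product: 6 1-bromo-2,5-dimethoxy-3-[2-(4-methoxyphenyl)ethenyl]benzene (E/Z mixture), via 4-methoxybenzylidene(triphenyl)phosphorane 5 (not isolated)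
Conditions: KOC(CH3)3, THF, 0 °C to rt
Reagents that add atoms: none
Why: Wittig olefination of a non-enolisable aryl aldehyde by a semi-stabilised benzylic ylide is reliable, and its lack of E/Z control is irrelevant here.

Step 4
Reactants: 6 1-bromo-2,5-dimethoxy-3-[2-(4-methoxyphenyl)ethenyl]benzene (E/Z mixture)
Product: 7 1-(3-bromo-2,5-dimethoxyphenyl)-2-(4-methoxyphenyl)ethane-1,2-dione
Conditions: I2 (0.5 equiv), DMSO, 150 °C
Reagents that add atoms: dimethyl sulfoxide, CS(C)=O (supplies both carbonyl oxygens)
Why: The iodine/DMSO oxidation of stilbenes to benzils (alkene iodination followed by Kornblum-type oxidations, with HI reoxidised to I2 by the solvent) should tolerate the aryl bromide and the aryl methyl ethers.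

Step 5
Reactants: 7 1-(3-bromo-2,5-dimethoxyphenyl)-2-(4-methoxyphenyl)ethane-1,2-dione; 8 2-methylbut-3-yn-2-ol
Product: 9 1-[3-(3-hydroxy-3-methylbut-1-yn-1-yl)-2,5-dimethoxyphenyl]-2-(4-methoxyphenyl)ethane-1,2-dione
Conditions: Pd(PPh3)2Cl2 (5 mol%), CuI (5 mol%), Et3N, DMF, 80 °C, argon
Reagents that add atoms: none
Why: Sonogashira coupling of an aryl bromide with a terminal propargylic alcohol is routine in warm Et3N/DMF, and the non-nucleophilic tertiary amine should leave the 1,2-diketone untouched.

Step 6
Reactants: 9 1-[3-(3-hydroxy-3-methylbut-1-yn-1-yl)-2,5-dimethoxyphenyl]-2-(4-methoxyphenyl)ethane-1,2-dione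
Product: 10 1-{3-[(Z)-3-hydroxy-3-methylbut-1-en-1-yl]-2,5-dimethoxyphenyl}-2-(4-methoxyphenyl)ethane-1,2-dione
Conditions: H2 (1 atm), 5% Pd/CaCO3 poisoned with Pb(OAc)2, quinoline, EtOAc, rt, stopped after one equivalent of H2
Reagents that add atoms: none
Why: Lindlar semihydrogenation delivers both hydrogens to the same face of the alkyne on the poisoned palladium surface, which should give the Z-alkene that later places the carbinol next to C8a, without reducing the diketone or the arenes.

Step 7
Reactants: 10 1-{3-[(Z)-3-hydroxy-3-methylbut-1-en-1-yl]-2,5-dimethoxyphenyl}-2-(4-methoxyphenyl)ethane-1,2-dione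
Product: 11 2-[(Z)-3-hydroxy-3-methylbut-1-en-1-yl]-6-[2-(4-methoxyphenyl)-2-oxoacetyl]cyclohexa-2,5-diene-1,4-dione
Conditions: (NH4)2Ce(NO3)6 (2.2 equiv), MeCN/H2O, 0 °C, 15 min; cold extractive work-up, crude quinone used at once
Reagents that add atoms: water, O (supplies both quinone oxygens)
Why: Oxidative demethylation of a 1,4-dimethoxyarene by tetravalent cerium (two one-electron oxidations, ipso attack of water, loss of methanol) should touch only the doubly oxygenated ring A, because the anisoyl ring is deactivated by its carbonyl, and the short cold contact time protects the allylic carbinol.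

Step 8
Reactants: 11 2-[(Z)-3-hydroxy-3-methylbut-1-en-1-yl]-6-[2-(4-methoxyphenyl)-2-oxoacetyl]cyclohexa-2,5-diene-1,4-dione
Product: 13 1-(5,8-dihydroxy-2,2-dimethyl-2H-chromen-6-yl)-2-(4-methoxyphenyl)ethane-1,2-dione, via 8aH-chromen-8-one dienol adduct 12 (not isolated)
Conditions: (±)-camphor-10-sulfonic acid (10 mol%), CH2Cl2 (0.005 M), argon, dark, 0 °C to rt; then wash with aqueous Na2S2O4
Reagents that add atoms: none
Why: The acid hydrogen-bonds to the C5 carbonyl, the carbonyl flanked by the acyl-bearing C6 and by C4a, and so polarises the C5–C4a=C8a enone; the tertiary hydroxyl held next to C8a by the Z-alkene adds to C8a to give dienol 12, which loses H-8a by tautomerisation and aromatises to the 5,8-diol 13. The closest known reaction type is the intramolecular oxa-Michael addition of a tethered alcohol to a benzoquinone with tautomerisation to the hydroquinone, the ring-forming counterpart of acid-catalysed alcohol addition to quinones. Ring B closes in a 6-endo-trig mode, for which the cis alkene preorganises the chain and the gem-dimethyl group biases the carbinol towards the ring. The sp3 centre at C8a in 12 is transient and is erased on aromatisation, so no stereocentre has to be controlled. The step needs site selectivity for C8a over C7, which is β to both the C5 carbonyl and the side-chain ketone and intrinsically more electrophilic; the short cis tether can reach only C8a, no external nucleophile is present, and hemiketal formation at C5 is reversible and returns 11. High dilution under argon disfavours bimolecular redox exchange between 13 and unconsumed 11, and the dithionite wash returns any chromenequinone formed in that way to 13.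

Step 9
Reactants: 13 1-(5,8-dihydroxy-2,2-dimethyl-2H-chromen-6-yl)-2-(4-methoxyphenyl)ethane-1,2-dione
Product: 14 dielsianone, 1-(5-hydroxy-8-methoxy-2,2-dimethyl-2H-chromen-6-yl)-2-(4-methoxyphenyl)ethane-1,2-dione
Conditions: CH3I (1.1 equiv), K2CO3 (1.1 equiv), degassed DMF, argon, rt
Reagents that add atoms: iodomethane, CI
Why: Williamson methylation with one equivalent of electrophile should take place at the free C8 phenol, because the C5 hydroxyl is locked in a six-membered hydrogen bond to the C6 ketone carbonyl and its phenoxide is far less nucleophilic.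

Compound list
1 | 2-hydroxy-5-methoxybenzaldehyde | COc1ccc(O)c(C=O)c1 | starting material
2 | 3-bromo-2-hydroxy-5-methoxybenzaldehyde | COc1cc(Br)c(O)c(C=O)c1 | intermediate
3 | 3-bromo-2,5-dimethoxybenzaldehyde | COc1cc(Br)c(OC)c(C=O)c1 | intermediate
4 | (4-methoxybenzyl)triphenylphosphonium chloride | COc1ccc(C[P+](c2ccccc2)(c2ccccc2)c2ccccc2)cc1.[Cl-] | starting material
5 | 4-methoxybenzylidene(triphenyl)phosphorane (ylide, not isolated) | COc1ccc(C=P(c2ccccc2)(c2ccccc2)c2ccccc2)cc1 | intermediate
6 | 1-bromo-2,5-dimethoxy-3-[2-(4-methoxyphenyl)ethenyl]benzene (E/Z mixture, geometry not defined) | COc1ccc(C=Cc2cc(OC)cc(Br)c2OC)cc1 | intermediate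
7 | 1-(3-bromo-2,5-dimethoxyphenyl)-2-(4-methoxyphenyl)ethane-1,2-dione | COc1ccc(C(=O)C(=O)c2cc(OC)cc(Br)c2OC)cc1 | intermediate
8 | 2-methylbut-3-yn-2-ol | CC(C)(O)C#C | starting material
9 | 1-[3-(3-hydroxy-3-methylbut-1-yn-1-yl)-2,5-dimethoxyphenyl]-2-(4-methoxyphenyl)ethane-1,2-dione | COc1ccc(C(=O)C(=O)c2cc(OC)cc(C#CC(C)(C)O)c2OC)cc1 | intermediate
10 | 1-{3-[(Z)-3-hydroxy-3-methylbut-1-en-1-yl]-2,5-dimethoxyphenyl}-2-(4-methoxyphenyl)ethane-1,2-dione | COc1ccc(C(=O)C(=O)c2cc(OC)cc(/C=C\C(C)(C)O)c2OC)cc1 | intermediate
11 | 2-[(Z)-3-hydroxy-3-methylbut-1-en-1-yl]-6-[2-(4-methoxyphenyl)-2-oxoacetyl]cyclohexa-2,5-diene-1,4-dione | COc1ccc(C(=O)C(=O)C2=CC(=O)C=C(/C=C\C(C)(C)O)C2=O)cc1 | intermediate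
12 | 1-(5-hydroxy-2,2-dimethyl-8-oxo-8,8a-dihydro-2H-chromen-6-yl)-2-(4-methoxyphenyl)ethane-1,2-dione (racemic at C8a, transient, not isolated) | COc1ccc(C(=O)C(=O)C2=CC(=O)C3OC(C)(C)C=CC3=C2O)cc1 | intermediate
13 | 1-(5,8-dihydroxy-2,2-dimethyl-2H-chromen-6-yl)-2-(4-methoxyphenyl)ethane-1,2-dione | COc1ccc(C(=O)C(=O)c2cc(O)c3c(c2O)C=CC(C)(C)O3)cc1 | intermediate
14 | dielsianone, 1-(5-hydroxy-8-methoxy-2,2-dimethyl-2H-chromen-6-yl)-2-(4-methoxyphenyl)ethane-1,2-dione | COc1ccc(C(=O)C(=O)c2cc(OC)c3c(c2O)C=CC(C)(C)O3)cc1 | target

Total step count: 9. Longest linear sequence: 9 steps (1 to 14).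

Steps most likely to fail

Step 8. The hindered tertiary hydroxyl may add slowly, so that the labile acylquinone decomposes. Alternatively, hydroquinone 13 may be oxidised by unconsumed 11 (redox exchange), which stalls the reaction because the reduced form of 11 cannot cyclise. The fallback replaces the redox-neutral isomerisation by an oxidation-driven cyclisation. Setting out from 10, an excess of (NH4)2Ce(NO3)6 (about 5 equiv) in MeCN/H2O at 0 °C to rt would demethylate ring A, let the carbinol add in the acidic medium and oxidise each adduct as it forms. All material would thus be funnelled to 6-[2-(4-methoxyphenyl)-2-oxoacetyl]-2,2-dimethyl-2H-chromene-5,8-dione F1. Reduction of F1 with Na2S2O4 in EtOAc/H2O should then rejoin the route at 13.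

Step 7. The acidic cerium medium may ionise the tertiary allylic carbinol (Z to E isomerisation, allylic transposition or dehydration), or the quinone may cyclise in the flask and be over-oxidised. The fallback runs the cerium oxidation before the acid-sensitive Z-allylic alcohol exists and regenerates the quinone under neutral conditions. Setting out from alkyne 9, (NH4)2Ce(NO3)6 in MeCN/H2O at 0 °C should give 2-(3-hydroxy-3-methylbut-1-yn-1-yl)-6-[2-(4-methoxyphenyl)-2-oxoacetyl]cyclohexa-2,5-diene-1,4-dione F2, whose propargylic carbinol does not ionise. Hydrogen over Pd/CaCO3 poisoned with Pb(OAc)2 would then reduce both the quinone and the alkyne to 1-{2,5-dihydroxy-3-[(Z)-3-hydroxy-3-methylbut-1-en-1-yl]phenyl}-2-(4-methoxyphenyl)ethane-1,2-dione F3, in which the C5 hydroxyl is deactivated by its hydrogen bond to the ketone. Ag2O with MgSO4 in Et2O at rt would oxidise F3 to 11, where the route is rejoined.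

Step 4. Iodonium formation on the electron-rich alkene may trigger attack of the ortho methoxy oxygen with loss of its methyl group (benzofuran formation), and ring iodination or ether cleavage by HI is possible at 150 °C. The fallback uses two mild steps. Setting out from 6, OsO4 (catalytic) with N-methylmorpholine N-oxide in acetone/H2O should give 1-(3-bromo-2,5-dimethoxyphenyl)-2-(4-methoxyphenyl)ethane-1,2-diol F4 as a mixture of diastereomers. A double Swern oxidation ((COCl)2, DMSO, Et3N, CH2Cl2, −78 °C), which oxidises both carbinols without C–C cleavage, would return to 7.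

Further compounds
F1 | step 8 | 6-[2-(4-methoxyphenyl)-2-oxoacetyl]-2,2-dimethyl-2H-chromene-5,8-dione | COc1ccc(C(=O)C(=O)C2=CC(=O)C3=C(C=CC(C)(C)O3)C2=O)cc1
F2 | step 7 | 2-(3-hydroxy-3-methylbut-1-yn-1-yl)-6-[2-(4-methoxyphenyl)-2-oxoacetyl]cyclohexa-2,5-diene-1,4-dione | COc1ccc(C(=O)C(=O)C2=CC(=O)C=C(C#CC(C)(C)O)C2=O)cc1
F3 | step 7 | 1-{2,5-dihydroxy-3-[(Z)-3-hydroxy-3-methylbut-1-en-1-yl]phenyl}-2-(4-methoxyphenyl)ethane-1,2-dione | COc1ccc(C(=O)C(=O)c2cc(O)cc(/C=C\C(C)(C)O)c2O)cc1
F4 | step 4 | 1-(3-bromo-2,5-dimethoxyphenyl)-2-(4-methoxyphenyl)ethane-1,2-diol (mixture of diastereomers, configuration not defined) | COc1ccc(C(O)C(O)c2cc(OC)cc(Br)c2OC)cc1
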